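The pyranone is cut at three bonds, O1–C8a, C4–C4a and O1–C2. Because O1 and the C4 carbonyl occupy adjacent carbons of ring A (C8a and C4a), an aryne spanning C4a–C8a can receive both atoms from a single carboxyl group. In the key step the aryne released by fluoride from an o-silylaryl triflate inserts into the C–O bond of an arylpropiolic acid and the resulting phenoxide closes ring C onto the ynone, giving the fully benzylated flavone in one operation. The precursors are a 2-silylaryl triflate carrying the C5–C7 oxygen pattern with C8 still C–H, and a catechol-protected arylpropiolic acid. C8 methoxylation, C3 hydroxylation and hydrogenolysis finish the route.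

Key step: step 9

Remark on the chemistry: the target has no stereocentre, so no configuration has to be set; benzyl is used for every hydroxyl that must be free at the end, so that one hydrogenolysis finishes the synthesis.

Step 1
Reactants: 1 3,5-dihydroxy-4-methoxybenzoic acid
Product: 2 benzyl 3,5-bis(benzyloxy)-4-methoxybenzoate
Conditions: BnBr (3.5 equiv), K2CO3, DMF, 60 °C
Reagents that add atoms: benzyl bromide, BrCc1ccccc1
Why: Williamson etherification of both phenols and SN2 esterification of the carboxylate should run in one pot and mask every acidic site as a benzyl group.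

Step 2
Reactants: 2 benzyl 3,5-bis(benzyloxy)-4-methoxybenzoate
Product: 3 [3,5-bis(benzyloxy)-4-methoxyphenyl]methanol
Conditions: LiAlH4, THF, 0 °C to rt
Reagents that add atoms: none
Why: Hydride reduction of the benzyl ester should give the primary benzylic alcohol, while aryl benzyl and methyl ethers are inert to LiAlH4.

Step 3
Reactants: 3 [3,5-bis(benzyloxy)-4-methoxyphenyl]methanol
Product: 4 3,5-bis(benzyloxy)-4-methoxybenzaldehyde
Conditions: activated MnO2 (excess), CH2Cl2, rt
Reagents that add atoms: none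
Why: Heterogeneous MnO2 oxidation is selective for benzylic alcohols and should stop cleanly at the aldehyde.

Step 4
Reactants: 4 3,5-bis(benzyloxy)-4-methoxybenzaldehyde
Product: 6 3,5-bis(benzyloxy)-4-methoxyphenol, via aryl formate 5 (not isolated)
Conditions: mCPBA, CH2Cl2, 0 °C to rt; aq. NaHCO3 wash, evaporate; K2CO3 (cat.), MeOH, rt
Reagents that add atoms: 3-chloroperoxybenzoic acid, OOC(=O)c1cccc(Cl)c1
Why: In this Dakin-type Baeyer–Villiger oxidation the electron-rich trioxygenated aryl group should migrate in the Criegee intermediate to give the aryl formate, which mild methanolysis converts into the phenol.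

Step 5
Reactants: 6 3,5-bis(benzyloxy)-4-methoxyphenol
Product: 7 3,5-bis(benzyloxy)-2-bromo-4-methoxyphenol
Conditions: NBS (1.0 equiv), CH2Cl2, −78 to 0 °C
Reagents that add atoms: N-bromosuccinimide, O=C1CCC(=O)N1Br
Why: Electrophilic aromatic bromination should occur ortho to the free hydroxyl; the two ortho positions are equivalent and the para position is blocked, so one monobromide is expected if one equivalent is added slowly in the cold.

Step 6
Reactants: 7 3,5-bis(benzyloxy)-2-bromo-4-methoxyphenol
Product: 10 3,5-bis(benzyloxy)-4-methoxy-2-(trimethylsilyl)phenyl trifluoromethanesulfonate, via aryl trimethylsilyl ether 8 (not isolated), via lithium 2-silylphenoxide 9 (not isolated)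
Conditions: (Me3Si)2NH, THF, 70 °C, evaporate; n-BuLi, THF, −78 °C; Tf2O, −78 °C to rt
Reagents that add atoms: hexamethyldisilazane, C[Si](C)(C)N[Si](C)(C)C; trifluoromethanesulfonic anhydride, O=S(=O)(OS(=O)(=O)C(F)(F)F)C(F)(F)F
Why: After O-silylation, bromine–lithium exchange should trigger a 1,3 oxygen-to-carbon silyl shift (retro-Brook rearrangement) that puts silicon on the former C–Br carbon and frees a phenoxide for triflation, the standard entry to o-silylaryl triflates.

Step 7
Reactants: 11 3,4-bis(benzyloxy)benzaldehyde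
Product: 12 1,2-bis(benzyloxy)-4-(2,2-dibromoethenyl)benzene
Conditions: CBr4, PPh3, CH2Cl2, 0 °C
Reagents that add atoms: carbon tetrabromide, BrC(Br)(Br)Br
Why: The first stage of the Corey–Fuchs sequence, a Wittig reaction of the dibromomethylene ylide formed in the flask, should convert the aldehyde into the 1,1-dibromoalkene.

Step 8
Reactants: 12 1,2-bis(benzyloxy)-4-(2,2-dibromoethenyl)benzene
Product: 14 3-[3,4-bis(benzyloxy)phenyl]prop-2-ynoic acid, via lithium acetylide 13 (not isolated)
Conditions: n-BuLi (2.2 equiv), THF, −78 °C; CO2, −78 °C to rt; aq. HCl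
Reagents that add atoms: carbon dioxide, O=C=O
Why: In the second Corey–Fuchs stage, elimination and bromine–lithium exchange should give the lithium acetylide, which is carboxylated by CO2 and protonated on work-up.

Step 9
Reactants: 10 3,5-bis(benzyloxy)-4-methoxy-2-(trimethylsilyl)phenyl trifluoromethanesulfonate; 14 3-[3,4-bis(benzyloxy)phenyl]prop-2-ynoic acid
Product: 17 5,7-bis(benzyloxy)-2-[3,4-bis(benzyloxy)phenyl]-6-methoxy-4H-chromen-4-one, via aryne 15 (not isolated), via o-hydroxyaryl ynone 16 (not isolated)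
Conditions: 10 (1.2 equiv), CsF (4 equiv), THF, 125 °C, sealed tube
Reagents that add atoms: none
Why: Fluoride removes the silyl group and expels triflate to give aryne 15, and the caesium carboxylate of 14 adds through oxygen at the aryne carbon remote from the flanking benzyloxy group (future C8a), because that ether polarises the strained triple bond and stabilises the aryl anion beside it (future C4a). The anion attacks the adjacent ester carbonyl and the four-membered alkoxide opens to the o-acylphenoxide 16, a net insertion of the aryne into the C–O bond of the acid, which is the known behaviour of fluoride-generated arynes towards carboxylic acids, arylpropiolic acids included. The phenoxide then closes ring C by 6-endo-dig oxa-Michael addition to the ynone, and the vinyl anion is protonated at C3. No stereocentre is formed. The step needs regiocontrol on the aryne, which the single alkoxy group next to the triple bond should secure since C8 is deliberately left as C–H, and it needs 6-endo over 5-exo closure, which the conjugate polarisation of the aryl ynone under hot aprotic fluoride conditions should favour.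

Step 10
Reactants: 17 5,7-bis(benzyloxy)-2-[3,4-bis(benzyloxy)phenyl]-6-methoxy-4H-chromen-4-one
Product: 18 5,7-bis(benzyloxy)-2-[3,4-bis(benzyloxy)phenyl]-8-iodo-6-methoxy-4H-chromen-4-one
Conditions: N-iodosuccinimide, CF3CO2H (cat.), MeCN, 0 °C to rt
Reagents that add atoms: N-iodosuccinimide, O=C1CCC(=O)N1I
Why: Electrophilic aromatic iodination should go to C8, the only free position of the phloroglucinol-type ring A and activated by O1 and the C5 and C7 ethers, in preference to ring B (deactivated by the conjugated pyranone) and C3.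

Step 11
Reactants: 18 5,7-bis(benzyloxy)-2-[3,4-bis(benzyloxy)phenyl]-8-iodo-6-methoxy-4H-chromen-4-one
Product: 19 5,7-bis(benzyloxy)-2-[3,4-bis(benzyloxy)phenyl]-6,8-dimethoxy-4H-chromen-4-one
Conditions: NaOMe, CuBr (cat.), MeOH/DMF, 100 °C
Reagents that add atoms: sodium methoxide, [Na+].[O-]C
Why: Copper-catalysed Ullmann-type C–O coupling of an aryl iodide with methoxide is established for 8-haloflavones, and benzyl ethers are inert to methoxide.

Step 12
Reactants: 19 5,7-bis(benzyloxy)-2-[3,4-bis(benzyloxy)phenyl]-6,8-dimethoxy-4H-chromen-4-one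
Product: 22 5,7-bis(benzyloxy)-2-[3,4-bis(benzyloxy)phenyl]-3-hydroxy-6,8-dimethoxy-4H-chromen-4-one, via 3-lithioflavone 20 (not isolated), via flavon-3-ylboronate 21 (not isolated)
Conditions: LDA, THF, −78 °C; B(OMe)3, −78 to 0 °C; AcOH, 30% aq. H2O2, 0 °C to rt
Reagents that add atoms: hydrogen peroxide, OO
Why: C3–H, vinylic and next to the coordinating C4 carbonyl, is the most acidic site left once C8 is substituted, so directed lithiation, borate trapping and oxidative 1,2-migration from boron to oxygen should deliver the flavonol, a known flavone-to-flavonol conversion.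

Step 13
Reactants: 22 5,7-bis(benzyloxy)-2-[3,4-bis(benzyloxy)phenyl]-3-hydroxy-6,8-dimethoxy-4H-chromen-4-one
Product: 23 2-(3,4-dihydroxyphenyl)-3,5,7-trihydroxy-6,8-dimethoxy-4H-chromen-4-one (3,5,7,3',4'-pentahydroxy-6,8-dimethoxyflavone)
Conditions: H2 (1 atm), 10% Pd/C, THF/MeOH, rt
Reagents that add atoms: none
Why: Catalytic hydrogenolysis should cleave all four aryl benzyl ethers at once, while the methyl ethers and the flavonol core are untouched under these mild conditions.

Compound list
1 | 3,5-dihydroxy-4-methoxybenzoic acid | COc1c(O)cc(C(=O)O)cc1O | starting material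
2 | benzyl 3,5-bis(benzyloxy)-4-methoxybenzoate | COc1c(OCc2ccccc2)cc(C(=O)OCc2ccccc2)cc1OCc1ccccc1 | intermediate
3 | [3,5-bis(benzyloxy)-4-methoxyphenyl]methanol | COc1c(OCc2ccccc2)cc(CO)cc1OCc1ccccc1 | intermediate
4 | 3,5-bis(benzyloxy)-4-methoxybenzaldehyde | COc1c(OCc2ccccc2)cc(C=O)cc1OCc1ccccc1 | intermediate
5 | 3,5-bis(benzyloxy)-4-methoxyphenyl formate | COc1c(OCc2ccccc2)cc(OC=O)cc1OCc1ccccc1 | intermediate (not isolated)
6 | 3,5-bis(benzyloxy)-4-methoxyphenol | COc1c(OCc2ccccc2)cc(O)cc1OCc1ccccc1 | intermediate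
7 | 3,5-bis(benzyloxy)-2-bromo-4-methoxyphenol | COc1c(OCc2ccccc2)cc(O)c(Br)c1OCc1ccccc1 | intermediate
8 | [3,5-bis(benzyloxy)-2-bromo-4-methoxyphenoxy]trimethylsilane | COc1c(OCc2ccccc2)cc(O[Si](C)(C)C)c(Br)c1OCc1ccccc1 | intermediate (not isolated)
9 | lithium 3,5-bis(benzyloxy)-4-methoxy-2-(trimethylsilyl)phenoxide | COc1c(OCc2ccccc2)cc([O-])c([Si](C)(C)C)c1OCc1ccccc1.[Li+] | intermediate (not isolated)
10 | 3,5-bis(benzyloxy)-4-methoxy-2-(trimethylsilyl)phenyl trifluoromethanesulfonate | COc1c(OCc2ccccc2)cc(OS(=O)(=O)C(F)(F)F)c([Si](C)(C)C)c1OCc1ccccc1 | intermediate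
11 | 3,4-bis(benzyloxy)benzaldehyde | O=Cc1ccc(OCc2ccccc2)c(OCc2ccccc2)c1 | starting material
12 | 1,2-bis(benzyloxy)-4-(2,2-dibromoethenyl)benzene | BrC(Br)=Cc1ccc(OCc2ccccc2)c(OCc2ccccc2)c1 | intermediate
13 | {[3,4-bis(benzyloxy)phenyl]ethynyl}lithium | [Li]C#Cc1ccc(OCc2ccccc2)c(OCc2ccccc2)c1 | intermediate (not isolated)
14 | 3-[3,4-bis(benzyloxy)phenyl]prop-2-ynoic acid | OC(=O)C#Cc1ccc(OCc2ccccc2)c(OCc2ccccc2)c1 | intermediate
15 | 3,5-bis(benzyloxy)-4-methoxybenzyne (1,2-didehydroarene between the former C–OTf and C–Si carbons) | COC1=C(OCc2ccccc2)C#CC=C1OCc1ccccc1 | intermediate (not isolated)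
16 | 1-[2,4-bis(benzyloxy)-6-hydroxy-3-methoxyphenyl]-3-[3,4-bis(benzyloxy)phenyl]prop-2-yn-1-one (present as its caesium phenoxide) | COc1c(OCc2ccccc2)cc(O)c(C(=O)C#Cc2ccc(OCc3ccccc3)c(OCc3ccccc3)c2)c1OCc1ccccc1 | intermediate (not isolated)
17 | 5,7-bis(benzyloxy)-2-[3,4-bis(benzyloxy)phenyl]-6-methoxy-4H-chromen-4-one | COc1c(OCc2ccccc2)cc2oc(-c3ccc(OCc4ccccc4)c(OCc4ccccc4)c3)cc(=O)c2c1OCc1ccccc1 | intermediate
18 | 5,7-bis(benzyloxy)-2-[3,4-bis(benzyloxy)phenyl]-8-iodo-6-methoxy-4H-chromen-4-one | COc1c(OCc2ccccc2)c(I)c2oc(-c3ccc(OCc4ccccc4)c(OCc4ccccc4)c3)cc(=O)c2c1OCc1ccccc1 | intermediate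
19 | 5,7-bis(benzyloxy)-2-[3,4-bis(benzyloxy)phenyl]-6,8-dimethoxy-4H-chromen-4-one | COc1c(OCc2ccccc2)c(OC)c2oc(-c3ccc(OCc4ccccc4)c(OCc4ccccc4)c3)cc(=O)c2c1OCc1ccccc1 | intermediate
20 | 5,7-bis(benzyloxy)-2-[3,4-bis(benzyloxy)phenyl]-3-lithio-6,8-dimethoxy-4H-chromen-4-one | COc1c(OCc2ccccc2)c(OC)c2oc(-c3ccc(OCc4ccccc4)c(OCc4ccccc4)c3)c([Li])c(=O)c2c1OCc1ccccc1 | intermediate (not isolated)
21 | dimethyl {5,7-bis(benzyloxy)-2-[3,4-bis(benzyloxy)phenyl]-6,8-dimethoxy-4-oxo-4H-chromen-3-yl}boronate | COc1c(OCc2ccccc2)c(OC)c2oc(-c3ccc(OCc4ccccc4)c(OCc4ccccc4)c3)c(B(OC)OC)c(=O)c2c1OCc1ccccc1 | intermediate (not isolated)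
22 | 5,7-bis(benzyloxy)-2-[3,4-bis(benzyloxy)phenyl]-3-hydroxy-6,8-dimethoxy-4H-chromen-4-one | COc1c(OCc2ccccc2)c(OC)c2oc(-c3ccc(OCc4ccccc4)c(OCc4ccccc4)c3)c(O)c(=O)c2c1OCc1ccccc1 | intermediate
23 | 2-(3,4-dihydroxyphenyl)-3,5,7-trihydroxy-6,8-dimethoxy-4H-chromen-4-one | COc1c(O)c(OC)c2oc(-c3ccc(O)c(O)c3)c(O)c(=O)c2c1O | target

Total step count: 13. Longest linear sequence: 11 steps (steps 1–6, then 9–13); steps 7–8 form the short convergent branch.

Steps most likely to fail

Step 9. Four processes could divert the key step: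
- protonation of the aryl anion before acyl transfer, which would end in simple O-arylation of the acid;
- thermal loss of CO2 from the propiolate;
- capture of the phenoxide by a second aryne;
- 5-exo closure in place of 6-endo closure.

The fallback sets out from 7 and 14 and forms the C4–C4a bond by organolithium acylation instead of aryne insertion. Acid 14 would be coupled with N,O-dimethylhydroxylamine hydrochloride (EDC hydrochloride, N-methylmorpholine, CH2Cl2) to give 3-[3,4-bis(benzyloxy)phenyl]-N-methoxy-N-methylprop-2-ynamide F1. Bromophenol 7 would be treated with n-BuLi (2.2 equiv, THF, −78 °C) to give lithium 3,5-bis(benzyloxy)-2-lithio-4-methoxyphenoxide F2. Acylation of F2 with F1 should give ynone 16 after aqueous work-up, now as an isolated compound. Heating 16 with Et2NH in EtOH (amine conjugate addition, then 6-endo addition–elimination) should close the pyranone, and the fallback rejoins the route at 17.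

Step 11. Reductive loss of iodine under the copper conditions, or opening of the pyranone by hot methoxide, could erode the methoxylation. The fallback sets out from 18 and builds the C8–O bond through boron. Miyaura borylation (bis(pinacolato)diboron, Pd(dppf)Cl2, KOAc, dioxane, 90 °C) should give 5,7-bis(benzyloxy)-2-[3,4-bis(benzyloxy)phenyl]-6-methoxy-8-(4,4,5,5-tetramethyl-1,3,2-dioxaborolan-2-yl)-4H-chromen-4-one F3. Oxidation with NaBO3·4H2O in THF/water should give 5,7-bis(benzyloxy)-2-[3,4-bis(benzyloxy)phenyl]-8-hydroxy-6-methoxy-4H-chromen-4-one F4. O-Methylation (MeI, K2CO3, acetone) then rejoins the route at 19.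

Step 12. The 3-lithio species could open ring C by β-elimination of the phenoxide, or LDA could deprotonate a benzylic ether CH2 instead. The fallback sets out from 19 and avoids carbanions. Epoxidation of the C2–C3 double bond with dimethyldioxirane (acetone/CH2Cl2, 0 °C) should give the racemic cis-fused 2,3-epoxide of 19 (2,3-epoxyflavanone) F5. Catalytic p-toluenesulfonic acid in CH2Cl2 should open and tautomerise it to the flavonol, rejoining the route at 22.

Further compounds
F1 | step 9 | 3-[3,4-bis(benzyloxy)phenyl]-N-methoxy-N-methylprop-2-ynamide | CON(C)C(=O)C#Cc1ccc(OCc2ccccc2)c(OCc2ccccc2)c1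
F2 | step 9 | lithium 3,5-bis(benzyloxy)-2-lithio-4-methoxyphenoxide | COc1c(OCc2ccccc2)cc([O-])c([Li])c1OCc1ccccc1.[Li+]
F3 | step 11 | 5,7-bis(benzyloxy)-2-[3,4-bis(benzyloxy)phenyl]-6-methoxy-8-(4,4,5,5-tetramethyl-1,3,2-dioxaborolan-2-yl)-4H-chromen-4-one | COc1c(OCc2ccccc2)c(B3OC(C)(C)C(C)(C)O3)c2oc(-c3ccc(OCc4ccccc4)c(OCc4ccccc4)c3)cc(=O)c2c1OCc1ccccc1
F4 | step 11 | 5,7-bis(benzyloxy)-2-[3,4-bis(benzyloxy)phenyl]-8-hydroxy-6-methoxy-4H-chromen-4-one | COc1c(OCc2ccccc2)c(O)c2oc(-c3ccc(OCc4ccccc4)c(OCc4ccccc4)c3)cc(=O)c2c1OCc1ccccc1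
F5 | step 12 | racemic cis-fused 2,3-epoxide of 19 (one enantiomer drawn) | COc1c(OCc2ccccc2)c(OC)c2O[C@]3(c4ccc(OCc5ccccc5)c(OCc5ccccc5)c4)O[C@@H]3C(=O)c2c1OCc1ccccc1
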